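**Strategy**

Both flavan units are traced to one building block, flavanone 7, whose pyranone ring is closed by forming the C-2–C-3 bond (ring F of the lower unit, ring C of the upper). In the key step a dirhodium carbenoid at C-3 inserts into the O-1–CH2 benzylic C–H bond of an ortho-benzyloxyaryl diazoketone. It exploits the hydridic C-2–H flanked by O-1 and the catechol ring (E or B), 1,6 to C-3, and sets C-2 by catalyst control. The four remaining stereocentres are relayed from C-2: the F-ring trans-diol through a bromohydrin and epoxide, the all-cis C-ring by aryl addition, hydroboration and oxidation–reduction.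

Key step: step 4

Remarks and assumptions:
- Ring letters: upper unit A (benzo), C (pyran), B (catechol); lower unit D, F, E. α means the face of the 2-aryl group.
- Rh2(PTTL)4 is dirhodium tetrakis[N-phthaloyl-tert-leucinate]. The enantiomer that delivers the 2S ketone is the one used; the first run shows the sense of induction.
- The descriptor of C-4 of the upper unit is S in the benzylated compounds 20–22 and R in 23 for the same geometry, because debenzylation changes the CIP ranking of the two aryl branches.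

**Route**

Step 1
Reactants: 1 1-(2,3,4-trihydroxyphenyl)ethan-1-one (gallacetophenone)
Product: 2 1-[3,4-bis(benzyloxy)-2-hydroxyphenyl]ethan-1-one
Conditions: BnBr (2.1 equiv), K2CO3, acetone, reflux
Reagents that add atoms: benzyl bromide BrCc1ccccc1
Why: Williamson etherification; the 2-hydroxyl is hydrogen-bonded to the acetyl group and is the least reactive, so the 3- and 4-hydroxyls should be benzylated selectively.

Step 2
Reactants: 2 1-[3,4-bis(benzyloxy)-2-hydroxyphenyl]ethan-1-one; 3 1,2-bis(benzyloxy)-4-(chloromethyl)benzene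
Product: 4 1-(3,4-bis(benzyloxy)-2-{[3,4-bis(benzyloxy)phenyl]methoxy}phenyl)ethan-1-one
Conditions: K2CO3, KI (cat.), DMF, 70 °C
Reagents that add atoms: none
Why: Williamson etherification of the chelated phenol under iodide catalysis installs the benzyl ether whose CH2 becomes C-2 and whose arene becomes the catechol ring.

Step 3
Reactants: 4 1-(3,4-bis(benzyloxy)-2-{[3,4-bis(benzyloxy)phenyl]methoxy}phenyl)ethan-1-one
Product: 6 1-(3,4-bis(benzyloxy)-2-{[3,4-bis(benzyloxy)phenyl]methoxy}phenyl)-2-diazoethan-1-one, via trifluoromethyl diketone 5 (not isolated)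
Conditions: LiN(SiMe3)2, THF, −78 °C, then CF3CO2CH2CF3; dilute HCl work-up; MsN3, Et3N, H2O (1 equiv), MeCN, rt
Reagents that add atoms: methanesulfonyl azide CS(=O)(=O)N=[N+]=[N-]; 2,2,2-trifluoroethyl trifluoroacetate O=C(OCC(F)(F)F)C(F)(F)F (trifluoroacetyl group of 5 only)
Why: Detrifluoroacetylative diazo transfer (Claisen activation of the methyl ketone, then Regitz-type diazo transfer with loss of the trifluoroacetyl group) should give the terminal diazoketone without touching the benzyl ethers.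

Step 4
Reactants: 6 1-(3,4-bis(benzyloxy)-2-{[3,4-bis(benzyloxy)phenyl]methoxy}phenyl)-2-diazoethan-1-one
Product: 7 (2S)-7,8-bis(benzyloxy)-2-[3,4-bis(benzyloxy)phenyl]-2,3-dihydro-4H-chromen-4-one
Conditions: Rh2(PTTL)4 (1 mol %, whichever enantiomer gives the 2S ketone), CH2Cl2, 0 °C, slow addition of 6
Reagents that add atoms: none
Why: Loss of N2 gives an electrophilic dirhodium carbenoid at C-3, which inserts in a concerted, hydride-transfer-like three-centre step into the C-2–H bond of the ortho benzyl ether, a bond made hydridic by O-1 and by the dioxygenated arene. The closest known reaction type is the dirhodium-carboxylate-catalysed intramolecular C–H insertion of ortho-alkoxyaryl diazoketones to 2-substituted chroman-4-ones, here run with a chiral carboxylate. The pyranone ring closes by 1,6-insertion through a six-membered transition state, because position 5 of the tether is the oxygen and no 1,5 C–H bond exists. The only new stereocentre, C-2, is set by the chiral ligand shell, which discriminates the two enantiotopic benzylic hydrogens; enantiomeric purity is to be checked and, if needed, raised by recrystallisation. The step needs chemoselectivity for C–H insertion over oxonium-ylide formation at O-1 followed by [1,2]-benzyl shift to a 2-benzylbenzofuran-3-one; the weakly basic, doubly ortho-flanked aryl ether oxygen, the strongly activated C–H bond and a bulky carboxylate catalyst at low temperature in a non-coordinating solvent should secure it.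

Step 5
Reactants: 7 (2S)-7,8-bis(benzyloxy)-2-[3,4-bis(benzyloxy)phenyl]-2,3-dihydro-4H-chromen-4-one
Product: 9 (2R,3R)-7,8-bis(benzyloxy)-2-[3,4-bis(benzyloxy)phenyl]-3-bromo-2,3-dihydro-4H-chromen-4-one (2,3-trans), via silyl enol ether 8 (not isolated)
Conditions: Me3SiOTf, Et3N, CH2Cl2, 0 °C; evaporation of volatiles; NBS, THF, −78 °C
Reagents that add atoms: N-bromosuccinimide O=C1CCC(=O)N1Br; trimethylsilyl trifluoromethanesulfonate C[Si](C)(C)OS(=O)(=O)C(F)(F)F (silyl group of 8 only)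
Why: Soft enolisation avoids the ring-opening enolate, and electrophilic α-bromination of the silyl enol ether should occur on the face opposite the 2-aryl group, giving the 2,3-trans bromide without bromination of the deactivated or only singly activated arenes.

Step 6
Reactants: 9 (2R,3R)-7,8-bis(benzyloxy)-2-[3,4-bis(benzyloxy)phenyl]-3-bromo-2,3-dihydro-4H-chromen-4-one
Product: 12 (2R,3R,4S)-7,8-bis(benzyloxy)-2-[3,4-bis(benzyloxy)phenyl]-3,4-dihydro-2H-chromene-3,4-diol (2,3-cis-3,4-trans), via bromohydrin 10 (not isolated), via epoxide 11 (not isolated)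
Conditions: NaBH4, THF/H2O, 0 °C; then K2CO3, H2O, 40 °C
Reagents that add atoms: water O
Why: Hydride reduction, intramolecular Williamson epoxide closure and solvolytic epoxide opening (the classical bromohydrin–epoxide route to flavan-3,4-diols): axial hydride delivery gives the 2,4-cis alcohol and thus the trans-bromohydrin 10, the C-4 alkoxide displaces bromide on the face of the 2-aryl group to give 11, and water opens 11 at the benzylic, O-7-stabilised C-4 anti to the C-3 oxygen, so C-3 (OH cis to the aryl group) and C-4 (OH trans to the C-3 OH) are both relayed from C-2.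

Step 7
Reactants: 12 (2R,3R,4S)-7,8-bis(benzyloxy)-2-[3,4-bis(benzyloxy)phenyl]-3,4-dihydro-2H-chromene-3,4-diol
Product: 13 (2R,3R,4S)-3,4,7,8-tetrakis(benzyloxy)-2-[3,4-bis(benzyloxy)phenyl]-3,4-dihydro-2H-chromene
Conditions: NaH, BnBr, Bu4NI (cat.), DMF, 0 °C to rt
Reagents that add atoms: benzyl bromide BrCc1ccccc1
Why: Williamson etherification of both secondary alkoxides gives base-stable, non-participating protection that survives organolithium, borane, oxidation and hydride steps and falls in the final hydrogenolysis.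

Step 8
Reactants: 13 (2R,3R,4S)-3,4,7,8-tetrakis(benzyloxy)-2-[3,4-bis(benzyloxy)phenyl]-3,4-dihydro-2H-chromene
Product: 14 (2R,3R,4S)-3,4,7,8-tetrakis(benzyloxy)-2-[3,4-bis(benzyloxy)phenyl]-6-bromo-3,4-dihydro-2H-chromene
Conditions: NBS, CH2Cl2/MeCN, −20 to 0 °C, dark
Reagents that add atoms: N-bromosuccinimide O=C1CCC(=O)N1Br
Why: Electrophilic aromatic bromination should go to C-6, which is para to O-1 and ortho to O-7 (resorcinol-type double activation), whereas C-5 and the catechol-ring positions are each activated by one oxygen only.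

Step 9
Reactants: 14 (2R,3R,4S)-3,4,7,8-tetrakis(benzyloxy)-2-[3,4-bis(benzyloxy)phenyl]-6-bromo-3,4-dihydro-2H-chromene; 7 (2S)-7,8-bis(benzyloxy)-2-[3,4-bis(benzyloxy)phenyl]-2,3-dihydro-4H-chromen-4-one
Product: 17 (2S)-7,8-bis(benzyloxy)-2-[3,4-bis(benzyloxy)phenyl]-4-{(2R,3R,4S)-3,4,7,8-tetrakis(benzyloxy)-2-[3,4-bis(benzyloxy)phenyl]-3,4-dihydro-2H-chromen-6-yl}-3,4-dihydro-2H-chromen-4-ol (C-4 epimers), via aryllithium 15 (not isolated), via arylcerium dichloride 16 (not isolated)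
Conditions: n-BuLi, THF, −78 °C; anhydrous CeCl3, THF, −78 °C; then 7, −78 to −40 °C; H2O quench
Reagents that add atoms: n-butyllithium [Li]CCCC (lithium of 15 only); cerium trichloride Cl[Ce](Cl)Cl (cerium dichloride group of 16 only)
Why: Bromine–lithium exchange, transmetalation and 1,2-addition of the weakly basic organocerium to the enolisable ketone should form the C-4(C ring)–C-6(D ring) bond under acid-free conditions that leave the ionisable C-4 ether of ring F untouched; the carbinol configuration is irrelevant because it is removed in step 10.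

Step 10
Reactants: 17 the tertiary carbinol from step 9
Product: 18 (2S)-7,8-bis(benzyloxy)-2-[3,4-bis(benzyloxy)phenyl]-4-{(2R,3R,4S)-3,4,7,8-tetrakis(benzyloxy)-2-[3,4-bis(benzyloxy)phenyl]-3,4-dihydro-2H-chromen-6-yl}-2H-chromene
Conditions: Burgess reagent, THF, 50 °C; chromatography on Et3N-deactivated silica, light excluded
Reagents that add atoms: none
Why: Burgess dehydration of the tertiary diaryl carbinol can only remove a hydrogen from C-3 and should give the 4-aryl-2H-chromene under neutral conditions with C-2 intact.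

Step 11
Reactants: 18 the 4-aryl-2H-chromene from step 10
Product: 20 (2R,3S,4S)-7,8-bis(benzyloxy)-2-[3,4-bis(benzyloxy)phenyl]-4-{(2R,3R,4S)-3,4,7,8-tetrakis(benzyloxy)-2-[3,4-bis(benzyloxy)phenyl]-3,4-dihydro-2H-chromen-6-yl}-3,4-dihydro-2H-chromen-3-ol (upper unit 2,3-trans-3,4-trans), via alkylborane 19 (not isolated)
Conditions: BH3·THF, THF, 0 °C to rt; NaOH, H2O2, 0 °C
Reagents that add atoms: hydrogen peroxide OO; borane–tetrahydrofuran [BH3-][O+]1CCCC1 (boron of 19 only)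
Why: Hydroboration–oxidation: borane adds syn across C-3–C-4 from the face opposite the adjacent 2-aryl group with boron at the less substituted C-3, so one event sets C-4 (ring D cis to ring B) and C-3 (OH trans to both), and the C–B bond is oxidised with retention.

Step 12
Reactants: 20 the 2,3-trans-3,4-trans alcohol from step 11
Product: 21 (2R,4S)-7,8-bis(benzyloxy)-2-[3,4-bis(benzyloxy)phenyl]-4-{(2R,3R,4S)-3,4,7,8-tetrakis(benzyloxy)-2-[3,4-bis(benzyloxy)phenyl]-3,4-dihydro-2H-chromen-6-yl}-2H-chromen-3(4H)-one (2,4-cis)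
Conditions: Dess–Martin periodinane, CH2Cl2, 0 °C to rt; used at once
Reagents that add atoms: none
Why: Dess–Martin oxidation under near-neutral conditions should give the flavan-3-one, whose 2,4-cis-diaryl arrangement (both groups pseudo-equatorial) is the thermodynamic one, so the two enolisable flanking centres are not at risk.

Step 13
Reactants: 21 the 2,4-cis-flavan-3-one from step 12
Product: 22 (2R,3R,4S)-7,8-bis(benzyloxy)-2-[3,4-bis(benzyloxy)phenyl]-4-{(2R,3R,4S)-3,4,7,8-tetrakis(benzyloxy)-2-[3,4-bis(benzyloxy)phenyl]-3,4-dihydro-2H-chromen-6-yl}-3,4-dihydro-2H-chromen-3-ol (upper unit all-cis)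
Conditions: LiBH(s-Bu)3 (L-selectride), THF, −78 °C; H2O quench
Reagents that add atoms: none
Why: Diastereoselective ketone reduction: the bulky hydride attacks along the equatorial trajectory and should give the axial 3-hydroxyl cis to both aryl groups, the same inversion tactic that converts 2,3-trans- into 2,3-cis-flavan-3-ols.

Step 14
Reactants: 22 the deca-O-benzyl all-cis dimer from step 13
Product: 23 (2R,3R,4S)-2-(3,4-dihydroxyphenyl)-6-[(2R,3R,4R)-2-(3,4-dihydroxyphenyl)-3,7,8-trihydroxy-3,4-dihydro-2H-chromen-4-yl]-3,4-dihydro-2H-chromene-3,4,7,8-tetrol (CNP0143773.1)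
Conditions: H2 (1 atm), Pd(OH)2/C, THF/MeOH, rt; filtration under argon, Sephadex LH-20
Reagents that add atoms: none
Why: Catalytic hydrogenolysis cleaves the ten O–benzyl bonds; the unhindered O–CH2Ph bonds should react before the ring C-4–O bond of ring F, so the reaction is stopped at the calculated hydrogen uptake and the air-sensitive polyphenol is handled under argon.

**Compound list**

1 | 1-(2,3,4-trihydroxyphenyl)ethan-1-one | CC(=O)c1ccc(O)c(O)c1O | starting material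
2 | 1-[3,4-bis(benzyloxy)-2-hydroxyphenyl]ethan-1-one | CC(=O)c1ccc(OCc2ccccc2)c(OCc2ccccc2)c1O | intermediate
3 | 1,2-bis(benzyloxy)-4-(chloromethyl)benzene | ClCc1ccc(OCc2ccccc2)c(OCc2ccccc2)c1 | starting material
4 | 1-(3,4-bis(benzyloxy)-2-{[3,4-bis(benzyloxy)phenyl]methoxy}phenyl)ethan-1-one | CC(=O)c1ccc(OCc2ccccc2)c(OCc2ccccc2)c1OCc1ccc(OCc2ccccc2)c(OCc2ccccc2)c1 | intermediate
5 | 1-(3,4-bis(benzyloxy)-2-{[3,4-bis(benzyloxy)phenyl]methoxy}phenyl)-4,4,4-trifluorobutane-1,3-dione | O=C(CC(=O)C(F)(F)F)c1ccc(OCc2ccccc2)c(OCc2ccccc2)c1OCc1ccc(OCc2ccccc2)c(OCc2ccccc2)c1 | intermediate (not isolated)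
6 | 1-(3,4-bis(benzyloxy)-2-{[3,4-bis(benzyloxy)phenyl]methoxy}phenyl)-2-diazoethan-1-one | [N-]=[N+]=CC(=O)c1ccc(OCc2ccccc2)c(OCc2ccccc2)c1OCc1ccc(OCc2ccccc2)c(OCc2ccccc2)c1 | intermediate
7 | (2S)-7,8-bis(benzyloxy)-2-[3,4-bis(benzyloxy)phenyl]-2,3-dihydro-4H-chromen-4-one | O=C1C[C@@H](c2ccc(OCc3ccccc3)c(OCc3ccccc3)c2)Oc2c1ccc(OCc1ccccc1)c2OCc1ccccc1 | intermediate
8 | {[(2S)-7,8-bis(benzyloxy)-2-[3,4-bis(benzyloxy)phenyl]-2H-chromen-4-yl]oxy}trimethylsilane | C[Si](C)(C)OC1=C[C@@H](c2ccc(OCc3ccccc3)c(OCc3ccccc3)c2)Oc2c1ccc(OCc1ccccc1)c2OCc1ccccc1 | intermediate (not isolated)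
9 | (2R,3R)-7,8-bis(benzyloxy)-2-[3,4-bis(benzyloxy)phenyl]-3-bromo-2,3-dihydro-4H-chromen-4-one | O=C1[C@H](Br)[C@@H](c2ccc(OCc3ccccc3)c(OCc3ccccc3)c2)Oc2c1ccc(OCc1ccccc1)c2OCc1ccccc1 | intermediate
10 | (2R,3S,4R)-7,8-bis(benzyloxy)-2-[3,4-bis(benzyloxy)phenyl]-3-bromo-3,4-dihydro-2H-chromen-4-ol (2,3-trans-3,4-trans) | O[C@H]1[C@H](Br)[C@@H](c2ccc(OCc3ccccc3)c(OCc3ccccc3)c2)Oc2c1ccc(OCc1ccccc1)c2OCc1ccccc1 | intermediate (not isolated)
11 | (2R,3R,4R)-7,8-bis(benzyloxy)-2-[3,4-bis(benzyloxy)phenyl]-3,4-epoxy-3,4-dihydro-2H-chromene (epoxide cis to the 2-aryl group) | O1[C@@H]2c3ccc(OCc4ccccc4)c(OCc4ccccc4)c3O[C@H](c3ccc(OCc4ccccc4)c(OCc4ccccc4)c3)[C@H]12 | intermediate (not isolated)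
12 | (2R,3R,4S)-7,8-bis(benzyloxy)-2-[3,4-bis(benzyloxy)phenyl]-3,4-dihydro-2H-chromene-3,4-diol | O[C@@H]1[C@@H](O)[C@@H](c2ccc(OCc3ccccc3)c(OCc3ccccc3)c2)Oc2c1ccc(OCc1ccccc1)c2OCc1ccccc1 | intermediate
13 | (2R,3R,4S)-3,4,7,8-tetrakis(benzyloxy)-2-[3,4-bis(benzyloxy)phenyl]-3,4-dihydro-2H-chromene | C(c1ccccc1)O[C@@H]1[C@@H](OCc2ccccc2)[C@@H](c2ccc(OCc3ccccc3)c(OCc3ccccc3)c2)Oc2c1ccc(OCc1ccccc1)c2OCc1ccccc1 | intermediate
14 | (2R,3R,4S)-3,4,7,8-tetrakis(benzyloxy)-2-[3,4-bis(benzyloxy)phenyl]-6-bromo-3,4-dihydro-2H-chromene | C(c1ccccc1)O[C@@H]1[C@@H](OCc2ccccc2)[C@@H](c2ccc(OCc3ccccc3)c(OCc3ccccc3)c2)Oc2c1cc(Br)c(OCc1ccccc1)c2OCc1ccccc1 | intermediate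
15 | 6-lithio derivative of 13 | C(c1ccccc1)O[C@@H]1[C@@H](OCc2ccccc2)[C@@H](c2ccc(OCc3ccccc3)c(OCc3ccccc3)c2)Oc2c1cc([Li])c(OCc1ccccc1)c2OCc1ccccc1 | intermediate (not isolated)
16 | 6-(dichlorocerio) derivative of 13 (trivalent cerium) | C(c1ccccc1)O[C@@H]1[C@@H](OCc2ccccc2)[C@@H](c2ccc(OCc3ccccc3)c(OCc3ccccc3)c2)Oc2c1cc([Ce](Cl)Cl)c(OCc1ccccc1)c2OCc1ccccc1 | intermediate (not isolated)
17 | (2S)-7,8-bis(benzyloxy)-2-[3,4-bis(benzyloxy)phenyl]-4-{(2R,3R,4S)-3,4,7,8-tetrakis(benzyloxy)-2-[3,4-bis(benzyloxy)phenyl]-3,4-dihydro-2H-chromen-6-yl}-3,4-dihydro-2H-chromen-4-ol (C-4 epimers) | C(c5ccccc5)Oc1ccc([C@H]2Oc3c(ccc(OCc5ccccc5)c3OCc3ccccc3)C(O)(c3cc4c(c(OCc5ccccc5)c3OCc3ccccc3)O[C@H](c3ccc(OCc5ccccc5)c(OCc5ccccc5)c3)[C@H](OCc3ccccc3)[C@H]4OCc3ccccc3)C2)cc1OCc1ccccc1 | intermediate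
18 | (2S)-7,8-bis(benzyloxy)-2-[3,4-bis(benzyloxy)phenyl]-4-{(2R,3R,4S)-3,4,7,8-tetrakis(benzyloxy)-2-[3,4-bis(benzyloxy)phenyl]-3,4-dihydro-2H-chromen-6-yl}-2H-chromene | C(c5ccccc5)Oc1ccc([C@H]2Oc3c(ccc(OCc5ccccc5)c3OCc3ccccc3)C(c3cc4c(c(OCc5ccccc5)c3OCc3ccccc3)O[C@H](c3ccc(OCc5ccccc5)c(OCc5ccccc5)c3)[C@H](OCc3ccccc3)[C@H]4OCc3ccccc3)=C2)cc1OCc1ccccc1 | intermediate
19 | 3-boranyl adduct of 18 (boron and H-4 on the face opposite ring B) | C(c5ccccc5)Oc1ccc([C@H]2Oc3c(ccc(OCc5ccccc5)c3OCc3ccccc3)[C@@H](c3cc4c(c(OCc5ccccc5)c3OCc3ccccc3)O[C@H](c3ccc(OCc5ccccc5)c(OCc5ccccc5)c3)[C@H](OCc3ccccc3)[C@H]4OCc3ccccc3)[C@@H]2B)cc1OCc1ccccc1 | intermediate (not isolated)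
20 | (2R,3S,4S)-7,8-bis(benzyloxy)-2-[3,4-bis(benzyloxy)phenyl]-4-{(2R,3R,4S)-3,4,7,8-tetrakis(benzyloxy)-2-[3,4-bis(benzyloxy)phenyl]-3,4-dihydro-2H-chromen-6-yl}-3,4-dihydro-2H-chromen-3-ol | C(c5ccccc5)Oc1ccc([C@H]2Oc3c(ccc(OCc5ccccc5)c3OCc3ccccc3)[C@@H](c3cc4c(c(OCc5ccccc5)c3OCc3ccccc3)O[C@H](c3ccc(OCc5ccccc5)c(OCc5ccccc5)c3)[C@H](OCc3ccccc3)[C@H]4OCc3ccccc3)[C@@H]2O)cc1OCc1ccccc1 | intermediate
21 | (2R,4S)-7,8-bis(benzyloxy)-2-[3,4-bis(benzyloxy)phenyl]-4-{(2R,3R,4S)-3,4,7,8-tetrakis(benzyloxy)-2-[3,4-bis(benzyloxy)phenyl]-3,4-dihydro-2H-chromen-6-yl}-2H-chromen-3(4H)-one | C(c5ccccc5)Oc1ccc([C@H]2Oc3c(ccc(OCc5ccccc5)c3OCc3ccccc3)[C@@H](c3cc4c(c(OCc5ccccc5)c3OCc3ccccc3)O[C@H](c3ccc(OCc5ccccc5)c(OCc5ccccc5)c3)[C@H](OCc3ccccc3)[C@H]4OCc3ccccc3)C2=O)cc1OCc1ccccc1 | intermediate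
22 | (2R,3R,4S)-7,8-bis(benzyloxy)-2-[3,4-bis(benzyloxy)phenyl]-4-{(2R,3R,4S)-3,4,7,8-tetrakis(benzyloxy)-2-[3,4-bis(benzyloxy)phenyl]-3,4-dihydro-2H-chromen-6-yl}-3,4-dihydro-2H-chromen-3-ol | C(c5ccccc5)Oc1ccc([C@H]2Oc3c(ccc(OCc5ccccc5)c3OCc3ccccc3)[C@@H](c3cc4c(c(OCc5ccccc5)c3OCc3ccccc3)O[C@H](c3ccc(OCc5ccccc5)c(OCc5ccccc5)c3)[C@H](OCc3ccccc3)[C@H]4OCc3ccccc3)[C@H]2O)cc1OCc1ccccc1 | intermediate
23 | (2R,3R,4S)-2-(3,4-dihydroxyphenyl)-6-[(2R,3R,4R)-2-(3,4-dihydroxyphenyl)-3,7,8-trihydroxy-3,4-dihydro-2H-chromen-4-yl]-3,4-dihydro-2H-chromene-3,4,7,8-tetrol | Oc1ccc([C@H]2Oc3c(ccc(O)c3O)[C@@H](c3cc4c(c(O)c3O)O[C@H](c3ccc(O)c(O)c3)[C@H](O)[C@H]4O)[C@H]2O)cc1O | target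

**Step count**

Total step count: 14. Longest linear sequence: 14 steps (1 → 23; flavanone 7 also enters step 9 as the second partner).

**Steps most likely to fail, with fallbacks**

Step 4. The carbenoid may be diverted to an oxonium ylide at O-1 with [1,2]-shift of the electron-rich benzyl group, or the insertion may proceed with too little enantioselection. The fallback sets out from 4 and returns at 7. Ketone 4 is converted with isopropenyl acetate and TsOH into the enol acetate F1. DDQ (2,6-dichloropyridine, LiClO4, 1,2-dichloroethane) then abstracts hydride from the dioxygenated benzyl ether, and the aryloxy-stabilised benzylic cation is captured by the enol acetate in a six-membered C-2–C-3 ring closure to give the racemic flavanone F2. Kinetic resolution by asymmetric transfer hydrogenation with RuCl[(R,R)-TsDPEN](p-cymene) and HCO2H/Et3N should reduce the 2R ketone to the cis-flavan-4-ol F3, which is separated, leaving the 2S ketone 7.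

Step 9. The organometallic may enolise the flavanone, with ring opening to the chalcone phenolate, or the hindered aryl nucleophile may add too slowly. The fallback sets out from 7 and 14 and returns at 18, bypassing 17. Ketone 7 is converted with Tf2O and 2,6-di-tert-butyl-4-methylpyridine into the enol triflate F7. Bromide 14 is converted with B2pin2, Pd(dppf)Cl2 and KOAc into the pinacol boronate F8. Suzuki–Miyaura coupling of the two [Pd(PPh3)4, K3PO4, dioxane/H2O] should give 18 directly.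

Step 6. Stereocontrol may be lost if the labile, O-7-activated epoxide opens through a free benzylic cation that is attacked from both faces, or if reduction gives the cis-bromohydrin, which cannot close the epoxide. The fallback sets out from 7 and returns at 12, bypassing 9. NaBH4 reduces 7 to the 2,4-cis-flavan-4-ol F4, and Burgess dehydration gives the flav-3-ene F5. A Prévost reaction (I2, silver benzoate, dry benzene) should then give the 3α,4β-dibenzoate F6: the iodonium ion forms anti to the 2-aryl group, benzoate opens it at benzylic C-4, the acyloxonium ion forms on the aryl face, and the second benzoate attacks C-4 from the opposite face. Methanolysis (K2CO3, MeOH) gives 12.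

Further compounds
F1 | step 4 | 1-(3,4-bis(benzyloxy)-2-{[3,4-bis(benzyloxy)phenyl]methoxy}phenyl)ethenyl acetate | CC(=O)OC(=C)c1ccc(OCc2ccccc2)c(OCc2ccccc2)c1OCc1ccc(OCc2ccccc2)c(OCc2ccccc2)c1
F2 | step 4 | racemic 7,8-bis(benzyloxy)-2-[3,4-bis(benzyloxy)phenyl]-2,3-dihydro-4H-chromen-4-one | O=C1CC(c2ccc(OCc3ccccc3)c(OCc3ccccc3)c2)Oc2c1ccc(OCc1ccccc1)c2OCc1ccccc1
F3 | step 4 | (2R,4R)-7,8-bis(benzyloxy)-2-[3,4-bis(benzyloxy)phenyl]-3,4-dihydro-2H-chromen-4-ol | O[C@@H]1C[C@H](c2ccc(OCc3ccccc3)c(OCc3ccccc3)c2)Oc2c1ccc(OCc1ccccc1)c2OCc1ccccc1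
F4 | step 6 | (2S,4S)-7,8-bis(benzyloxy)-2-[3,4-bis(benzyloxy)phenyl]-3,4-dihydro-2H-chromen-4-ol | O[C@H]1C[C@@H](c2ccc(OCc3ccccc3)c(OCc3ccccc3)c2)Oc2c1ccc(OCc1ccccc1)c2OCc1ccccc1
F5 | step 6 | (2S)-7,8-bis(benzyloxy)-2-[3,4-bis(benzyloxy)phenyl]-2H-chromene | C1=C[C@@H](c2ccc(OCc3ccccc3)c(OCc3ccccc3)c2)Oc2c1ccc(OCc1ccccc1)c2OCc1ccccc1
F6 | step 6 | (2R,3S,4S)-7,8-bis(benzyloxy)-2-[3,4-bis(benzyloxy)phenyl]-3,4-dihydro-2H-chromene-3,4-diyl dibenzoate (2,3-cis-3,4-trans) | O=C(c1ccccc1)O[C@@H]1[C@@H](OC(=O)c2ccccc2)[C@@H](c2ccc(OCc3ccccc3)c(OCc3ccccc3)c2)Oc2c1ccc(OCc1ccccc1)c2OCc1ccccc1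
F7 | step 9 | (2S)-7,8-bis(benzyloxy)-2-[3,4-bis(benzyloxy)phenyl]-2H-chromen-4-yl trifluoromethanesulfonate | O=S(=O)(OC1=C[C@@H](c2ccc(OCc3ccccc3)c(OCc3ccccc3)c2)Oc2c1ccc(OCc1ccccc1)c2OCc1ccccc1)C(F)(F)F
F8 | step 9 | (2R,3R,4S)-3,4,7,8-tetrakis(benzyloxy)-2-[3,4-bis(benzyloxy)phenyl]-6-(4,4,5,5-tetramethyl-1,3,2-dioxaborolan-2-yl)-3,4-dihydro-2H-chromene | C(c1ccccc1)O[C@@H]1[C@@H](OCc2ccccc2)[C@@H](c2ccc(OCc3ccccc3)c(OCc3ccccc3)c2)Oc2c1cc(B3OC(C)(C)C(C)(C)O3)c(OCc1ccccc1)c2OCc1ccccc1
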